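The constants are invented; no experiment stands behind them.

1.20 is the number to hold on to: incoming ligand charged per starting complex charged, the ligand cover. Each exchange consumes one incoming ligand, and full conversion to complex with two exchanged asks for 2 per starting complex, so incoming ligand is the limiting reagent.

| flask | starting complex | incoming ligand | time | remark |
|---|---|---|---|---|
| oak | 0.20 M | 0.240 M | 40 s | a closed flask charged with all of it at once and left for 40 s |
| elm | 0.20 M (fed, over 40.0 s) | 0.240 M | 40 s | all but starting complex at the start; starting complex goes in evenly over 40.0 s, the run ends at 40 s |
| alder | 0.20 M | 0.240 M |  | one stirred flow tank at steady state, fed with the mixture as stated, mean residence time 40 s |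
| cedar | 0.20 M | 0.240 M |  | one stirred flow tank at steady state, fed with the mixture as stated, mean residence time 200 s |

    leaving ligand + incoming ligand ⇌ idle adduct, settled at all times (K1 = 8.6 L mol⁻¹)
    starting complex + incoming ligand → leaving ligand + complex with one exchanged (k2 = 1.7 L mol⁻¹ s⁻¹)
    complex with one exchanged + incoming ligand → leaving ligand + complex with two exchanged (k3 = 1.3 L mol⁻¹ s⁻¹)

- the set-up with the highest amount of complex with two exchanged at the outlet or at the end, in percent of the starting complex put in ("none" if the first two lie within 2 percentage points) (oak / elm / alder / cedar / none)
- amount of complex with two exchanged at the outlet or at the end, in percent of the starting complex put in, oak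
- amount of complex with two exchanged at the outlet or at the end, in percent of the starting complex put in, elm
- amount of complex with two exchanged at the outlet or at the end, in percent of the starting complex put in, alder
- amount of complex with two exchanged at the outlet or at the end, in percent of the starting complex put in, cedar

- leaving ligand is meant together with its idle adduct
- the stated concentrations are those of everything mixed, before any reaction; amounts are the same in each set-up
- the feed brings no volume worth counting
- run time (oak): 40 s

1. In oak, starting complex has a half-life of 1.70 s by step 2 alone with the ligand as charged, so the run spans 23.5 half-lives. Yet the reckoning below leaves 0.200 of the charge as starting complex.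

2. Both exchanges in oak run on the same free incoming ligand, so their ratio, the selectivity factor 0.765, stays frozen while that ligand falls. The mixture then depends on how far the exchanges have gone, not on the clock. The share with one exchanged is the share left raised to this ratio, minus the share left, divided by the ratio's shortfall from one.

3. With 0.200 left, oak holds 0.391 with one exchanged and 0.409 with two. That makes 1.21 exchanges per starting complex, which matches the cover. So my reckoning puts oak's end point near 40.9%, and it goes no further.

4. The half-life holds for ligand as charged. Each exchange removes one incoming ligand and frees a leaving ligand, which at that ligand level stands 2.06 times as much in idle adduct as free. Free incoming ligand therefore falls and the clock stretches.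

The forecast, on the ground that the leaving ligand “ties up incoming ligand as the adduct”, names cedar best, with 38.4% for oak, 39.2% for elm, 32.7% for alder and 42.7% for cedar.

Oak ends at 38.4%, below the reckoned end point, and after 400 s it reads 40.3%. The best set-up is cedar at 42.6%, against 39.3% for elm and 32.8% for alder. Cedar's outlet carries 31.6% starting complex and 25.8% with one exchanged, which makes 1.11 exchanges per starting complex, 92.5% of the cover. Alder, with 39.4% starting complex at its outlet, has used 77.8% of the cover.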